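**Retrosynthetic overview** (labdane numbering)
1. The target comes from labda-7,13Z-diene-15,19-diol by C15 allylic oxidation, C19-O angeloylation and CHO to CO2H oxidation. Both CH2OH groups and the C3 methylene arise in one hydride operation on a 3-oxo-15,19-diester, which also releases the auxiliary.
2. The Δ7 alkene comes from the Δ8(17) alkene by hydrogen-atom-transfer isomerisation.
3. Key disconnection: C4–C5, with C10–C9 formed in the same event. C4 of an acyclic α-methyl-β-keto ester is oxidised to an electrophilic α-radical, a one-electron enolonium equivalent, and bonds to the nucleophilic alkene carbon C5. Ring A closes first and ring B second, which sets C4, C5, C9 and C10 at once.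
4. The acyclic chain is C5 + C10 + C5. C2–C1 is made by β-keto ester dianion alkylation. C12–C11 is made by copper dienolate γ-allylation of geranyl bromide, which also sets 13Z.

Assumption: the sense of induction of the (1R,2S,5R)-8-phenylmenthyl ester in step 6 follows the stacked-phenyl model given there (the sense that leads to the natural podocarpate series); if it proved opposite, the commercial enantiomer of the auxiliary would be used with no other change.

**Step 1**
Reactants: 1 3-methylbut-2-enoic acid; 2 geranyl bromide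
Product: 6 methyl (2Z,6E)-farnesoate, via dilithium dienolate 3 (not isolated), via lithium copper(I) dienolate 4 (not isolated), via lithium (2Z,6E)-farnesoate 5 (not isolated)
Conditions: LDA (2.1 equiv), THF, −78 to 0 °C; CuI (1.1 equiv), −78 °C; 2, −78 to −20 °C; then MeI (5 equiv), DMPU, rt
Reagents that add atoms: iodomethane, CI (ester CH3); lithium diisopropylamide, CC(C)[N-]C(C)C.[Li+] (Li of 3–5 only); copper(I) iodide, [Cu+].[I-] (Cu of 4 only)
Why: Copper(I) dienolate γ-allylation (vinylogous alkylation): lithium alone alkylates at Cα, Cu(I) moves attack to Cγ with SN2 opening of the prenyl-type bromide, the metal bridging carboxylate O and Cγ holds the dienolate s-cis so the new CH2 ends cis to the carboxylate (2Z), the 6E alkene of 2 is untouched, and the carboxylate is O-methylated in the same flask.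

**Step 2**
Reactants: 6 methyl (2Z,6E)-farnesoate
Product: 7 methyl (2Z,6E,10E)-12-hydroxyfarnesoate
Conditions: SeO2 (0.2 equiv), t-BuOOH (3 equiv), salicylic acid (0.1 equiv), CH2Cl2, 0 °C to rt
Reagents that add atoms: tert-butyl hydroperoxide, CC(C)(C)OO (source of the new O, passed on through catalytic SeO2, O=[Se]=O)
Why: Riley-type SeO2 allylic oxidation (ene reaction then [2,3]-shift) picks the E-methyl of the terminal isopropylidene group, because Δ2 is deactivated by the ester and the internal Δ6 alkene is more hindered, and it gives the (10E)-allylic alcohol.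

**Step 3**
Reactants: 7 methyl (2Z,6E,10E)-12-hydroxyfarnesoate
Product: 8 methyl (2Z,6E,10E)-12-bromofarnesoate
Conditions: PBr3 (0.4 equiv), Et2O, 0 °C
Reagents that add atoms: phosphorus tribromide, BrP(Br)Br
Why: SN2 displacement of the phosphite ester of a primary allylic alcohol gives the primary bromide at 0 °C without allylic shift or loss of alkene geometry.

**Step 4**
Reactants: 9 ethyl 2-methyl-3-oxobutanoate; 10 (−)-8-phenylmenthol
Product: 11 (1R,2S,5R)-8-phenylmenthyl 2-methyl-3-oxobutanoate (C2 epimers)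
Conditions: DMAP (0.3 equiv), toluene, reflux, EtOH distilled off
Reagents that add atoms: none
Why: DMAP-catalysed transesterification of an enolisable β-keto ester is driven by removal of ethanol, and the C2 centre may stay a mixture because it becomes planar in steps 5 and 6.

**Step 5**
Reactants: 11 8-phenylmenthyl 2-methyl-3-oxobutanoate; 8 methyl (2Z,6E,10E)-12-bromofarnesoate
Product: 13 1-methyl 16-[(1R,2S,5R)-8-phenylmenthyl] (2Z,6E,10E)-3,7,11,15-tetramethyl-14-oxohexadeca-2,6,10-trienedioate (C15 epimers), via sodium lithium dianion 12 (not isolated)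
Conditions: NaH (1.1 equiv), THF, 0 °C; n-BuLi (1.05 equiv), 0 °C; 8, 0 °C; aq. HCl
Reagents that add atoms: sodium hydride, [Na+].[H-], and n-butyllithium, [Li]CCCC (counter-ions of 12 only)
Why: Huckin–Weiler β-keto ester dianion alkylation: only the more basic terminal carbanion attacks the primary allylic bromide (SN2) and forms C2–C1, while the β,β-disubstituted enoate is inert at 0 °C.

**Step 6 (key step)**
Reactants: 13 acyclic trienyl α-methyl-β-keto ester
Product: 16 15-methyl 19-[(1R,2S,5R)-8-phenylmenthyl] (4R,5R,9S,10R,13Z)-3-oxolabda-8(17),13-diene-15,19-dioate, via C4 radical 14 (not isolated), via C8 radical 15 (not isolated)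
Conditions: Mn(OAc)3·2H2O (2.2 equiv), Cu(OAc)2·H2O (1.0 equiv), degassed AcOH (0.05 M), 25 °C; minor diastereomer removed by chromatography
Reagents that add atoms: none
Why: Mn(III)-based oxidative free-radical polyene cyclisation: the Mn(III) enolate collapses to the electrophilic α-keto-ester radical 14 (a one-electron enolonium equivalent, so C4, natively a nucleophilic α-carbon, bonds to the equally nucleophilic alkene carbon C5); two 6-endo closures through a chair–chair array of the E,E-diene form ring A then ring B with trans-anti C5/C10/C9 (9β side chain) and, with the carbonyl dipoles opposed, the ester axial at C4; the stacked phenyl of the auxiliary covers the Si face of C4 so C5 enters on the Re face and fixes the absolute sense; the Z-enoate stays out because 6-endo attack at C14 is polarity-mismatched and 5-exo attack at fully substituted C13 is too hindered; and Cu(II) oxidises tertiary radical 15 to the 8(17)-alkene.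

**Step 7**
Reactants: 16 3-oxolabda-8(17),13-diene diester
Product: 17 15-methyl 19-[(1R,2S,5R)-8-phenylmenthyl] (4R,5R,9S,10R,13Z)-3-oxolabda-7,13-diene-15,19-dioate
Conditions: Co(salen-tBu,tBu)Cl (3 mol %), PhSiH3 (6 mol %), benzene, 22 °C
Reagents that add atoms: none
Why: Cobalt-hydride hydrogen-atom-transfer (MHAT) alkene isomerisation: reversible H-atom addition to the 1,1-disubstituted alkene gives the C8 radical, the bulky Co(II) takes H back from the accessible C7–H rather than the buried C9–H, and the trisubstituted Δ7 and Δ13 alkenes no longer react, so C9 and the 13Z geometry are kept.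

**Step 8**
Reactants: 17 3-oxolabda-7,13-diene diester
Product: 19 (4S,5R,9S,10R,13Z)-labda-7,13-diene-15,19-diol, via C3 tosylhydrazone 18 (not isolated)
Conditions: TsNHNH2 (1.5 equiv), PPTS (cat.), 4 Å MS, THF, 65 °C; then LiAlH4 (10 equiv), 0 °C to reflux; H2O/NaOH work-up; 10 recovered
Reagents that add atoms: p-toluenesulfonyl hydrazide, Cc1ccc(cc1)S(=O)(=O)NN (its atoms stand only in 18 and leave again)
Why: Caglioti reduction: hydride adds to the C=N of the tosylhydrazone, and loss of sulfinate and N2 leaves the C3 methylene, while the same LiAlH4 reduces the hindered axial ester to the 19-CH2OH (freeing the auxiliary) and the enoate 1,2 to the Z-allylic alcohol, with no stereocentre touched (C4 changes from R to S only through CIP priorities).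

**Step 9**
Reactants: 19 labda-7,13Z-diene-15,19-diol
Product: 20 (4S,5R,9S,10R,13Z)-19-hydroxylabda-7,13-dien-15-al
Conditions: activated MnO2 (20 equiv), CH2Cl2, 0 °C to rt
Reagents that add atoms: none
Why: MnO2 oxidises only the allylic alcohol and leaves the saturated neopentyl 19-OH alone, and nerol-type Z-allylic alcohols give the Z-enal under these neutral conditions.

**Step 10**
Reactants: 20 19-hydroxylabda-7,13Z-dien-15-al; 21 angelic acid
Product: 23 (4S,5R,9S,10R,13Z)-19-angeloyloxylabda-7,13-dien-15-al, via mixed anhydride 22 (not isolated)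
Conditions: 21 (3 equiv), 2,4,6-trichlorobenzoyl chloride (3 equiv), Et3N (3 equiv), toluene, rt, salts filtered off; then 20, 80 °C
Reagents that add atoms: 2,4,6-trichlorobenzoyl chloride, O=C(Cl)c1c(Cl)cc(Cl)cc1Cl (its atoms stand only in 22)
Why: Yamaguchi mixed-anhydride esterification run without DMAP: the only free OH attacks the less shielded angeloyl carbonyl, and the absence of a nucleophilic catalyst avoids the addition–elimination path that turns angelate into tiglate.

**Step 11**
Reactants: 23 19-angeloyloxylabda-7,13Z-dien-15-al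
Product: 24 (4S,5R,9S,10R,13Z)-19-angeloyloxylabda-7,13-dien-15-oic acid (target)
Conditions: NaClO2, NaH2PO4, 2-methyl-2-butene, t-BuOH/H2O, 0 °C to rt
Reagents that add atoms: sodium chlorite, [Na+].[O-]Cl=O
Why: Pinnick oxidation converts the enal to the acid at buffered pH without Z/E drift, and the scavenger removes HOCl so the Δ7 alkene and the angelate survive.

**Compound list**
1 | 3-methylbut-2-enoic acid (senecioic acid) | CC(C)=CC(=O)O | starting material
2 | geranyl bromide, (2E)-1-bromo-3,7-dimethylocta-2,6-diene | CC(C)=CCC/C(C)=C/CBr | starting material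
3 | dilithium 3-methylbuta-1,3-diene-1,1-diolate | C=C(C)C=C([O-])[O-].[Li+].[Li+] | intermediate
4 | lithium copper(I) 3-methylbuta-1,3-diene-1,1-diolate | C=C(C)C=C([O-])[O-].[Li+].[Cu+] | intermediate
5 | lithium (2Z,6E)-3,7,11-trimethyldodeca-2,6,10-trienoate | CC(C)=CCC/C(C)=C/CC/C(C)=C\C(=O)[O-].[Li+] | intermediate
6 | methyl (2Z,6E)-3,7,11-trimethyldodeca-2,6,10-trienoate | CC(C)=CCC/C(C)=C/CC/C(C)=C\C(=O)OC | intermediate
7 | methyl (2Z,6E,10E)-12-hydroxy-3,7,11-trimethyldodeca-2,6,10-trienoate | OC/C(C)=C/CC/C(C)=C/CC/C(C)=C\C(=O)OC | intermediate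
8 | methyl (2Z,6E,10E)-12-bromo-3,7,11-trimethyldodeca-2,6,10-trienoate | BrC/C(C)=C/CC/C(C)=C/CC/C(C)=C\C(=O)OC | intermediate
9 | ethyl 2-methyl-3-oxobutanoate (racemic) | CCOC(=O)C(C)C(C)=O | starting material
10 | (−)-8-phenylmenthol, (1R,2S,5R)-5-methyl-2-(2-phenylpropan-2-yl)cyclohexan-1-ol | CC(C)(c1ccccc1)[C@@H]2CC[C@@H](C)C[C@H]2O | starting material
11 | (1R,2S,5R)-8-phenylmenthyl 2-methyl-3-oxobutanoate (C2 epimers) | CC(C)(c1ccccc1)[C@@H]2CC[C@@H](C)C[C@H]2OC(=O)C(C)C(C)=O | intermediate
12 | sodium lithium dianion of 11 | CC(C)(c1ccccc1)[C@@H]2CC[C@@H](C)C[C@H]2OC([O-])=C(C)C([O-])=C.[Na+].[Li+] | intermediate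
13 | 1-methyl 16-(8-phenylmenthyl) (2Z,6E,10E)-3,7,11,15-tetramethyl-14-oxohexadeca-2,6,10-trienedioate (C15 epimers) | CC(C)(c1ccccc1)[C@@H]2CC[C@@H](C)C[C@H]2OC(=O)C(C)C(=O)CC/C(C)=C/CC/C(C)=C/CC/C(C)=C\C(=O)OC | intermediate
14 | C4 (α-keto-ester) radical of 13 | CC(C)(c1ccccc1)[C@@H]2CC[C@@H](C)C[C@H]2OC(=O)[C](C)C(=O)CC/C(C)=C/CC/C(C)=C/CC/C(C)=C\C(=O)OC | intermediate
15 | bicyclic tertiary C8 radical | CC(C)(c1ccccc1)[C@@H]2CC[C@@H](C)C[C@H]2OC(=O)[C@@]3(C)C(=O)CC[C@]4(C)[C@@H](CC/C(C)=C\C(=O)OC)[C](C)CC[C@@H]34 | intermediate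
16 | 15-methyl 19-(8-phenylmenthyl) (4R,5R,9S,10R,13Z)-3-oxolabda-8(17),13-diene-15,19-dioate (4β-axial ester, 5α-H, 9β side chain, 10β-Me) | CC(C)(c1ccccc1)[C@@H]2CC[C@@H](C)C[C@H]2OC(=O)[C@@]3(C)C(=O)CC[C@]4(C)[C@@H](CC/C(C)=C\C(=O)OC)C(=C)CC[C@@H]34 | intermediate
17 | 15-methyl 19-(8-phenylmenthyl) (4R,5R,9S,10R,13Z)-3-oxolabda-7,13-diene-15,19-dioate | CC(C)(c1ccccc1)[C@@H]2CC[C@@H](C)C[C@H]2OC(=O)[C@@]3(C)C(=O)CC[C@]4(C)[C@@H](CC/C(C)=C\C(=O)OC)C(C)=CC[C@@H]34 | intermediate
18 | C3 tosylhydrazone of 17 (C=N geometry not defined) | CC(C)(c1ccccc1)[C@@H]2CC[C@@H](C)C[C@H]2OC(=O)[C@@]3(C)C(=NNS(=O)(=O)c5ccc(C)cc5)CC[C@]4(C)[C@@H](CC/C(C)=C\C(=O)OC)C(C)=CC[C@@H]34 | intermediate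
19 | (4S,5R,9S,10R,13Z)-labda-7,13-diene-15,19-diol | OC[C@@]1(C)CCC[C@]2(C)[C@@H](CC/C(C)=C\CO)C(C)=CC[C@@H]12 | intermediate
20 | (4S,5R,9S,10R,13Z)-19-hydroxylabda-7,13-dien-15-al | OC[C@@]1(C)CCC[C@]2(C)[C@@H](CC/C(C)=C\C=O)C(C)=CC[C@@H]12 | intermediate
21 | angelic acid, (2Z)-2-methylbut-2-enoic acid | C/C=C(/C)C(=O)O | starting material
22 | angelic 2,4,6-trichlorobenzoic anhydride | C/C=C(/C)C(=O)OC(=O)c1c(Cl)cc(Cl)cc1Cl | intermediate
23 | (4S,5R,9S,10R,13Z)-19-angeloyloxylabda-7,13-dien-15-al | C/C=C(/C)C(=O)OC[C@@]1(C)CCC[C@]2(C)[C@@H](CC/C(C)=C\C=O)C(C)=CC[C@@H]12 | intermediate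
24 | (4S,5R,9S,10R,13Z)-19-angeloyloxylabda-7,13-dien-15-oic acid | C/C=C(/C)C(=O)OC[C@@]1(C)CCC[C@]2(C)[C@@H](CC/C(C)=C\C(=O)O)C(C)=CC[C@@H]12 | target

**Totals:** 11 steps in all. The longest linear sequence is 10 steps (steps 1–3 and 5–11).

**Steps most likely to fail**

**Step 6 (key cyclisation).** The risks are a modest facial bias from the auxiliary, premature oxidation of the C10 radical, and capture of radical 15 by the enoate. The fallback sets out from 13 and returns at 16. It replaces metal oxidation by a redox-neutral group-transfer chain. Compound 13 is selenenylated at C4 (NaH, PhSeCl) to the α-phenylselenyl β-keto ester F3. Irradiation in benzene gives the same electrophilic C4 radical, and the C8 radical is now trapped quickly by PhSe transfer to give the bicyclic 8-phenylselenide F4. H2O2/pyridine then triggers selenoxide syn-elimination to 16. Any Δ7 isomer formed alongside it converges in step 7.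

**Step 8 (one-pot hydrazone and hydride reduction).** The risks are slow condensation next to the quaternary C4 and Δ2-alkene formation in place of reduction. The fallback sets out from 17 and returns at 19. It removes the oxygen through sulfur. Ethane-1,2-dithiol/BF3·OEt2 converts 17 into the 3,3-ethylenedithio ketal F5. Acetone-deactivated Raney nickel desulfurises it to the 3-deoxy diester F6 while sparing the trisubstituted alkenes. LiAlH4 in refluxing THF then gives 19 and returns the auxiliary.

**Step 1 (α/γ, SN2/SN2′ and Z/E selectivity of the copper dienolate).** The fallback sets out from 2 and returns at 6. It fixes the geometry by a stereospecific coupling. The dianion of methyl acetoacetate (NaH, n-BuLi) is alkylated with 2 to give methyl (6E)-7,11-dimethyl-3-oxododeca-6,10-dienoate F1. Tf2O with aqueous Me4NOH in toluene at 0 °C gives the (2E)-enol triflate F2, in which the chain is cis to the ester. MeMgBr with catalytic Fe(acac)3 (THF/NMP, −30 °C) then replaces OTf by CH3 with retention and gives 6.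

Further compounds
F1 | step 1 | methyl (6E)-7,11-dimethyl-3-oxododeca-6,10-dienoate | CC(C)=CCC/C(C)=C/CCC(=O)CC(=O)OC
F2 | step 1 | methyl (2E,6E)-7,11-dimethyl-3-(trifluoromethylsulfonyloxy)dodeca-2,6,10-trienoate | CC(C)=CCC/C(C)=C/CC/C(OS(=O)(=O)C(F)(F)F)=C\C(=O)OC
F3 | step 6 | C4-phenylselenyl derivative of 13 (C4 epimers) | CC(C)(c1ccccc1)[C@@H]2CC[C@@H](C)C[C@H]2OC(=O)C(C)([Se]c3ccccc3)C(=O)CC/C(C)=C/CC/C(C)=C/CC/C(C)=C\C(=O)OC
F4 | step 6 | 15-methyl 19-(8-phenylmenthyl) (4R,5R,9R,10S,13Z)-3-oxo-8-phenylselenyllabd-13-ene-15,19-dioate (C8 not defined) | CC(C)(c1ccccc1)[C@@H]2CC[C@@H](C)C[C@H]2OC(=O)[C@@]3(C)C(=O)CC[C@]4(C)[C@@H](CC/C(C)=C\C(=O)OC)C(C)([Se]c5ccccc5)CC[C@@H]34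
F5 | step 8 | 3,3-ethylenedithio ketal of 17 | CC(C)(c1ccccc1)[C@@H]2CC[C@@H](C)C[C@H]2OC(=O)[C@@]3(C)C5(SCCS5)CC[C@]4(C)[C@@H](CC/C(C)=C\C(=O)OC)C(C)=CC[C@@H]34
F6 | step 8 | 15-methyl 19-(8-phenylmenthyl) (5R,9S,10R,13Z)-labda-7,13-diene-15,19-dioate with 4β-axial ester | CC(C)(c1ccccc1)[C@@H]2CC[C@@H](C)C[C@H]2OC(=O)[C@@]3(C)CCC[C@]4(C)[C@@H](CC/C(C)=C\C(=O)OC)C(C)=CC[C@@H]34
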